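No rate constants are on the table yet, so you keep books on the initiator, which begins the chains.

| setting | amber | green | east | south |
|---|---|---|---|---|
| free monomer | 2.4 M | 2.4 M | 2.4 M | 2.4 M |
| protic impurity | 0.48 M | 1.1 M | 0.720 M | 0.720 M |
| initiator | 98 mM | 98 mM | 98 mM | 98 mM |
| stray impurity | 16 mM | 16 mM | 16 mM | 16 mM |
| remark | run made earlier | run made earlier |  |  |
| time |  |  | 20 min | 5.0 min |

| run | time / min | monomer in chains / % |
|---|---|---|
| amber | 1.00 | 1.8 |
| amber | 3.00 | 7.6 |
| amber | 6.00 | 13.6 |
| amber | 8.00 | 16.9 |
| amber | 12.0 | 24.7 |
| green | 1.00 | 2.1 |
| green | 2.00 | 4.9 |
| green | 3.00 | 7.0 |
| green | 6.00 | 11.0 |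
| green | 12.0 | 19.7 |

(scatter of a reading: 0.5 percentage points)

- the average divides the monomer in chains by the number of chains begun, living and dead together
- reactions considered so far: free monomer + initiator -> living end + monomer in chains; free monomer + living end -> monomer in chains + living end; initiator -> spent initiator A; initiator + stray impurity -> spent initiator B; protic impurity + free monomer -> quenched substrate
- the earlier runs do not show the number of chains; that part of a forecast is a guess

- which of the two ends with the longer chains by the average number of monomer units in a chain (chains begun, living or dead) ("neither" if they lie within 10%) (east / south / neither)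
- average number of monomer units in a chain (chains begun, living or dead) at the end, east
- average number of monomer units in a chain (chains begun, living or dead) at the end, south

Here is my ledger, the same for east and south. Of 98 mM of initiator charged, the first entry goes to the stray impurity: I book one initiator for each of its 16 mM. The step to spent initiator A I book at nil, a guess these runs can't test. The balance, 82.0 mM, is the chain budget, initiator charged less stray impurity charged, with one chain begun per mole. Average length is then monomer in chains, as a concentration, over the budget.

Free monomer gets the same treatment, by fraction left. I book one free monomer per protic impurity, so chains in east and south can reach 70.0% of the charge. Assuming the protic impurity in the amber run has used up its 0.48 M by 6.00 min, the readings there then give the fraction left a time constant of 32.8 min.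

For south, the runs read 11.6% (amber) and 9.67% (green) at 5.0 min. Interpolated to 0.720 M, that is 10.9%, so with the budget fully begun, south comes to 3.18 units. For east, interpolation gives 22.8% at 12.0 min. Running the time constant on to 20 min gives 33.0%, so east comes to 9.65 units, longer than south.

The forecast says east, with 16 units for east and 5.3 for south, on “roughly 50 mM of chains, perhaps 30–80”. My budget stands at 82.0 mM, and my lengths come out shorter than the forecast's; that is where we part.

The flask gives east: 9.24 units for east, 3.31 for south.

    free monomer + initiator → living end + monomer in chains (k = 0.00498 M⁻¹ s⁻¹)
    free monomer + living end → monomer in chains + living end, rate k2*[living end]*[free monomer] (k = 0.00569 M⁻¹ s⁻¹)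
    initiator → spent initiator A (k = 5.17 × 10⁻⁷ s⁻¹)
    initiator + stray impurity → spent initiator B (k = 1.76 M⁻¹ s⁻¹)
    protic impurity + free monomer → quenched substrate (k = 0.00270 M⁻¹ s⁻¹)

East ends with 0.0820 M of living end, level with the budget, and south with 0.0772 M. Now take a neighbouring flask, which is east with 0.039 M of initiator. Its budget is 23.0 mM, and the flask holds 0.0233 M of living end. Its 11.0% of monomer in chains over that budget makes about 11.5 units, and the neighbouring flask gives 11.3.

The earlier runs and the new flask were computed for substances that don't exist.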